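## Structural features

Oncostemonol B (15) consists of two benzene rings, ring A and ring B, each oxygenated at C1 and C3 and joined through C5 by one unbranched sixteen-carbon chain that runs from C1' on ring A to C16' on ring B. The chain carries a single double bond, C8'=C9', at its midpoint with Z geometry, and since there is no stereogenic centre this geometry is the only stereochemical element. Ring B is a free resorcinol, whereas ring A carries one free hydroxyl and one acetate, and this ester alone breaks the twofold symmetry of the skeleton. The fragile groups are the aryl acetate (lost or transferred by bases, nucleophiles and Lewis acids), the Z-alkene (isomerised or hydrohalogenated by strong acid, hydrogen halides and halogen radicals) and the electron-rich rings (oxidation, C-alkylation). The real difficulty is not the carbon skeleton but securing a geometrically pure Z-alkene, freeing four phenols without touching that alkene, and placing one acetate on one of four symmetry-equivalent hydroxyls, which can only be done statistically. The key step uses the 1,3-dioxygenated, 5-alkylated pattern of each ring. A 3-alkylcyclobut-2-enone supplies C1, C4, C5, C6 and the C1 oxygen, and an alkoxyalkyne supplies C2, C3 and the C3 oxygen, so the chain necessarily ends up meta to both oxygens.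

## Logic of the disconnections

15 to 14. The bond cut is the acyl C–O bond of the acetate on ring A. It is the most labile bond in 15 and the only feature that distinguishes the two rings, so it is introduced last. The gain is a twofold-symmetric precursor in which all four hydroxyls are equivalent. The demand on the forward step is that acylation stops after one of four equivalent sites, which needs a deficit of acylating agent, a separation and recycling.

14 to 12. The two O–CH2 bonds of the ethyl ethers are restored, because the ring-forming step delivers each arene with one free and one ethylated oxygen. Nothing is gained in skeleton; the gain is that 12 is the direct output of the annulation. The forward step must cleave two aryl ethyl ethers while C8'=C9' is exposed to neither free hydrogen halide nor radicals.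

12 to 6 and 7. In each arene the bonds C1–C2 and C3–C4 are cut, which are the bonds to the two carbons that come from 7, so two molecules of 7 are needed for one of 6. The bond C1–C6 is recognised as a connection that is broken and re-made during the cascade. Per ring this is three bond-forming events, two of them new connections. This removes both aromatic rings at once and leaves a chain that ends in two four-membered enones. The forward step must run a four-stage pericyclic sequence at both termini of one molecule. The ketene intermediates must react with 7 and not with the Z-alkene or with phenolic O–H, and the regiochemistry of the ketene–alkyne union must place the ethoxy group meta to the hydroxyl.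

6 to 2 and 3. The bond between C3 of each four-membered ring and the terminal chain carbon (C1' and C16') is cut, so two molecules of 3 are joined to one of 2. The ring is a purchasable four-carbon electrophile (3) whose carbonyl addition and hydrolysis transposes into the 3-alkyl enone, and the chain becomes the dinucleophile 4, with 5 as the addition product. The gain is a simple α,ω-dibromide. The forward step needs carbonyl addition to outrun enolisation of 3 at both ends, and a hydrolysis mild enough for the alkene.

2 to 1. The C8'=C9' double bond is cut into two identical terminal-alkene halves, so two molecules of 1 give one of 2. This makes use of the symmetry of 2 and reduces the whole chain to one nine-carbon building block. The forward step must deliver the alkene with kinetic Z selectivity and without double-bond migration.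

## Other disconnections considered

Alternative 1: The cut is at C7'–C8' and C9'–C10', the two sp3–sp2 bonds that flank the alkene. The molecule would then be assembled from two molecules of 1-(7-iodoheptyl)-3,5-bis(methoxymethoxy)benzene A1 and one of acetylene A2.
- Forward key step: A1 would be converted by iodine–lithium exchange and transmetalation into a lithium dialkylcuprate, which adds syn across A2. The resulting Z-alkenylcuprate would be alkylated in the same flask by more A1 to give (Z)-1,16-bis[3,5-bis(methoxymethoxy)phenyl]hexadec-8-ene A3. Dilute acid would then release 14.
- In favour: the Z geometry comes from a stereospecific syn addition, which is better than the catalyst-controlled step 1 of the chosen plan. The acetal groups leave under mild protic acid that does not endanger C8'=C9', which is better than step 4. The arenes are bought, so no ring has to be built.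
- Against: A1 is not a catalogue compound and needs its own sequence of perhaps four or five steps, including acetal protection with a carcinogenic chloromethyl ether. The organometallic stage needs a pyrophoric alkyllithium, gaseous A2 and stoichiometric copper. The alkyllithium may metalate the ring position between the two acetal oxygens. Alkylation of an alkenylcuprate by an unactivated primary iodide is the sluggish half and usually needs a strongly coordinating cosolvent.
- Comparison: on structure, the alternative keeps both arenes from purchased material and builds only the two bonds next to the alkene, whereas the chosen plan builds both arenes and takes the whole chain from one symmetric dibromide. On stereocontrol and on deprotection the alternative is the better plan. On the endgame from 14 to 15 the two are equal, since both face the same statistical acetylation. On step economy the chosen plan, five steps from purchasable materials, should be clearly shorter. Mechanistically the alternative is polar organocopper chemistry at low temperature, whereas the chosen plan is a neutral thermal cascade.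

Alternative 2: The cut is one ring C–C bond per arene, so both rings are traced back to open-chain polyketide termini.
- Forward key step: (Z)-octadec-9-enedioic acid A4 would be extended at both carboxyl carbons to the bis(3,5,7-triketo ester) dimethyl (15Z)-3,5,7,24,26,28-hexaoxotriacont-15-enedioate A5. Base would then induce two intramolecular aldol condensations (C2 onto the C7 ketone at each end) with dehydration and enolisation, giving dimethyl 6,6'-[(Z)-hexadec-8-ene-1,16-diyl]bis(2,4-dihydroxybenzoate) A6. Ester hydrolysis and decarboxylation of A6 would lead to 14.
- In favour: A4 is a fermentation-derived diacid whose Z geometry is fixed by its origin, which is better than any catalyst- or reagent-controlled olefin synthesis in the chosen plan. The phenols appear free, so no O-dealkylation is needed next to the alkene, which is again better than step 4.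
- Against: A5 requires twofold C-acylation of polyanions of β-dicarbonyl esters, a class of reaction that tends to be low-yielding. Polyketones such as A5 have several competing cyclisation modes (pyranone formation, Claisen-type closure). Two further operations are needed after A6.
- Comparison: on structure, the alternative carries an extra ester carbon on each ring that must be removed again, whereas the chosen plan delivers the rings with one ethyl ether each to cleave. The step count is about equal (activation and chain extension, cyclisation, hydrolysis–decarboxylation, acetylation). The ring-forming step makes one C–C bond per arene under equilibrating basic conditions where the folding mode must be controlled. The cascade of the chosen plan fixes the substitution pattern by orbital polarisation under neutral conditions, so the chosen plan should be the more reliable at the key step. The alternative is superior in alkene integrity and in avoiding ether cleavage.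

Alternative 3: The cut is at C1'–C2' and C15'–C16', the bonds between the benzylic and homobenzylic carbons.
- Forward key step: 3,5-dimethoxytoluene A7 would be metalated at its methyl group with a mixed lithium–potassium amide base. Two equivalents of the benzylic anion would displace both bromides of (Z)-1,14-dibromotetradec-7-ene A8 to give (Z)-1,16-bis(3,5-dimethoxyphenyl)hexadec-8-ene A9. Fourfold demethylation would then give 14.
- In favour: A7 is cheap and purchasable, the arenes are bought, and one C–C-forming operation joins all three pieces. With A8 made by a Z-selective alkene construction analogous to step 1, the sequence would be four steps, one fewer than the chosen plan, so it is better on step economy. Because A9 carries no free phenol, its ether cleavage generates no hydrogen halide before work-up, which is arguably cleaner for the alkene than step 4.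
- Against: a very strong base meets a primary alkyl bromide, so elimination competes with substitution. Ring metalation between the two methoxy groups competes with benzylic metalation. The monoalkylated benzylic position remains acidic and can be alkylated again. Four methyl ethers must then be cleaved with a Lewis acid in the presence of the Z-alkene.
- Comparison: on structure, the alternative uses the arene with its methyl carbon as the benzylic chain terminus and needs a fourteen-carbon dihalide, whereas the chosen plan needs the sixteen-carbon dihalide and builds the rings around its ends. The alternative is shorter and cheaper, and on those points it is the better plan. The chosen plan avoids strongly basic conditions in the presence of alkyl halides and builds the substitution pattern with inherent regiocontrol. The two are equal in the final acetylation and equal in their dependence on a kinetically Z-selective route to the chain.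

Key step: step 3

Remark on the chemistry: 1, 3, 7 (as its solution in hexanes) and the ruthenium catalyst of step 1 are taken to be purchasable. The four hydroxyl groups of 14 are symmetry-equivalent, so a single acetylation at any of them gives 15. Steps 1, 2 and 3 each consume two molecules of one building block (1, 3 and 7 respectively) per molecule of product.

Step 1
Reactants: 1 9-bromonon-1-ene (2 equiv)
Product: 2 (Z)-1,16-dibromohexadec-8-ene
Conditions: RuC35H47N3O4 (1 mol %; Ru(NO3)(=CH-C6H4-2-OiPr) bound to a C,C-chelating 1-(adamant-1-yl)-3-(2,6-diisopropylphenyl)imidazolin-2-ylidene metalated at an adamantyl carbon), THF, 35 °C, static vacuum; chromatography on AgNO3-impregnated silica gel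
Reagents that add atoms: 9-bromonon-1-ene (second molecule of 1), C=CCCCCCCCBr
Why: Z-selective olefin homometathesis in which two molecules of the terminal alkene 1 are joined: the chelated carbene enforces a side-bound ruthenacyclobutane in which both alkyl substituents point away from the N-aryl group, so cycloreversion should release the Z-alkene and one molecule of ethylene, which is pumped off. Primary alkyl bromides do not interact with the ruthenium alkylidene; the C8'=C9' geometry of the target is set here, and any E isomer is removed at this non-polar stage on AgNO3-impregnated silica gel.

Step 2
Reactants: 2 (Z)-1,16-dibromohexadec-8-ene; 3 3-ethoxycyclobut-2-en-1-one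
Product: 6 3,3'-[(Z)-hexadec-8-ene-1,16-diyl]bis(cyclobut-2-en-1-one), via bis-Grignard reagent 4 (not isolated), via bis-carbinol 5 (not isolated)
Conditions: Mg turnings (I2-activated, 4 equiv), THF, 45 °C, slow addition of 2; then added to 3 (2.4 equiv), THF, −78 °C; then 1 M HCl, 0 °C → rt
Reagents that add atoms: 3-ethoxycyclobut-2-en-1-one (second equivalent of 3), CCOC1=CC(=O)C1; water, O
Why: Twofold magnesium insertion into the primary C–Br bonds, 1,2-addition of each carbon–magnesium terminus of 4 to the carbonyl group of one molecule of the vinylogous ester 3 at −78 °C (two molecules of 3 per molecule of 2), and Stork–Danheiser transposition: acid ionises the tertiary allylic carbinol 5 to an ethoxy-stabilised cyclobutenyl cation, water adds at the ethoxy-bearing carbon and ethanol is lost, giving the 3-alkylcyclobutenone. The two carbinol stereocentres of 5 form without control and vanish in the hydrolysis; the remote Z-alkene is inert to magnesium, to the Grignard reagent and to cold dilute acid.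

Step 3
Reactants: 6 3,3'-[(Z)-hexadec-8-ene-1,16-diyl]bis(cyclobut-2-en-1-one); 7 ethoxyacetylene (ethoxyethyne)
Product: 12 5,5'-[(Z)-hexadec-8-ene-1,16-diyl]bis(3-ethoxyphenol), via bis(vinylketene) 8 (not isolated), via bis(vinylcyclobutenone) 9 (not isolated), via bis(dienylketene) 10 (not isolated), via bis(cyclohexadienone) 11 (not isolated)
Conditions: 7 (8 equiv, commercial solution in hexanes), toluene (0.3 M in 6), sealed tube, 80 °C, Ar, dark; concentrate; then K2CO3, MeOH, rt
Reagents that add atoms: ethoxyacetylene (second equivalent of 7), CCOC#C
Why: Danheiser benzannulation (thermal aromatic annulation of a cyclobutenone with an alkoxyalkyne), run here at both chain termini of one substrate, so that one molecule of 6 takes up two molecules of 7. Near 80 °C each four-membered ring of 6 undergoes four-electron conrotatory opening of its C1–C4 bond to a vinylketene (8). The ketene C=C then adds 7 in a [2+2] cycloaddition in which the nucleophilic unsubstituted alkyne carbon bonds to the ketene carbonyl carbon and the ethoxy-bearing carbon to the ketene α-carbon, giving the 3-ethoxy-4-alkenylcyclobutenone (9), whose sp3 ring carbon is a transient stereocentre of no consequence. A second four-electron opening gives the dienylketene (10), and rings A and B are each closed by a thermal six-electron disrotatory electrocyclisation that joins the former carbonyl carbon to the former ring CH2; tautomerisation of the cyclohexa-2,4-dienone (11) gives the phenol, so no stereocentre remains. Per arene this is three C–C bond-forming events: two new bonds to the alkyne carbons and re-closure of the C1–C4 connection broken in the first opening. The regiochemistry (ethoxy meta to hydroxyl, chain meta to both) follows from the polarisation of the ynol ether and does not depend on the substrate. The selectivity needed is reaction of the ketenes with 7 and not with the remote, unactivated Z-alkene or with phenolic O–H of product already formed; the large excess of the far more nucleophilic 7 secures this, and the K2CO3/MeOH treatment cleaves any aryl ester formed by O-acylation.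

Step 4
Reactants: 12 5,5'-[(Z)-hexadec-8-ene-1,16-diyl]bis(3-ethoxyphenol)
Product: 14 5,5'-[(Z)-hexadec-8-ene-1,16-diyl]bis(benzene-1,3-diol), via tetrakis(dibromoboryl) ether 13 (not isolated)
Conditions: BBr3 (8 equiv), 2,6-di-tert-butyl-4-methylpyridine (2.2 equiv), CH2Cl2, −78 → 0 °C, Ar, dark; then H2O, 0 °C
Reagents that add atoms: none
Why: Lewis-acid cleavage of aryl alkyl ethers: BBr3 binds each ethoxy oxygen and bromide attacks the ethyl CH2 group (SN2), so the aryl C–O bonds stay intact and 13 is hydrolysed to 14 at work-up. The two phenols of 12 release HBr on borylation; the hindered pyridine, which binds protons but not boron halides, holds it as a pyridinium salt, so that neither ionic hydrobromination nor bromine-radical Z/E isomerisation of C8'=C9' is expected.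

Step 5
Reactants: 14 5,5'-[(Z)-hexadec-8-ene-1,16-diyl]bis(benzene-1,3-diol)
Product: 15 oncostemonol B (3-[(8Z)-16-(3,5-dihydroxyphenyl)hexadec-8-en-1-yl]-5-hydroxyphenyl acetate)
Conditions: Ac2O (0.9 equiv, slow addition), Et3N (1.2 equiv), THF, 0 °C → rt; chromatography; recovered 14 resubmitted
Reagents that add atoms: acetic anhydride, CC(=O)OC(C)=O
Why: Base-promoted O-acetylation of a phenol; since the four hydroxyls of 14 are symmetry-equivalent, the first acetylation can only give 15. Selectivity against further acetylation rests on the deficit of anhydride and slow addition, on the polarity differences between 14, 15 and more highly acetylated material, and on recycling (recovered 14 directly, over-acetylated fractions after K2CO3/MeOH).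

## Compound list

1 | 9-bromonon-1-ene | C=CCCCCCCCBr | starting material
2 | (Z)-1,16-dibromohexadec-8-ene | BrCCCCCCC/C=C\CCCCCCCBr | intermediate
3 | 3-ethoxycyclobut-2-en-1-one | CCOC1=CC(=O)C1 | starting material
4 | [(Z)-hexadec-8-ene-1,16-diyl]bis(magnesium bromide) | Br[Mg]CCCCCCC/C=C\CCCCCCC[Mg]Br | intermediate
5 | 1,1'-[(Z)-hexadec-8-ene-1,16-diyl]bis(3-ethoxycyclobut-2-en-1-ol), mixture of diastereomers at the two carbinol carbons | CCOC1=CC(O)(CCCCCCC/C=C\CCCCCCCC2(O)C=C(OCC)C2)C1 | intermediate
6 | 3,3'-[(Z)-hexadec-8-ene-1,16-diyl]bis(cyclobut-2-en-1-one) | O=C1C=C(CCCCCCC/C=C\CCCCCCCC2=CC(=O)C2)C1 | intermediate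
7 | ethoxyacetylene (ethoxyethyne) | CCOC#C | starting material
8 | (11Z)-3,20-dimethylidenedocosa-1,11,21-triene-1,22-dione | O=C=CC(=C)CCCCCCC/C=C\CCCCCCCC(=C)C=C=O | intermediate
9 | 4,4'-[(10Z)-icosa-1,10,19-triene-2,19-diyl]bis(3-ethoxycyclobut-2-en-1-one), mixture of diastereomers at the two ring CH carbons | CCOC1=CC(=O)C1C(=C)CCCCCCC/C=C\CCCCCCCC(=C)C1C(=O)C=C1OCC | intermediate
10 | (3E,13Z,23E)-3,24-diethoxy-5,22-dimethylidenehexacosa-1,3,13,23,25-pentaene-1,26-dione | O=C=C/C(OCC)=C\C(=C)CCCCCCC/C=C\CCCCCCCC(=C)/C=C(OCC)\C=C=O | intermediate
11 | 5,5'-[(Z)-hexadec-8-ene-1,16-diyl]bis(3-ethoxycyclohexa-2,4-dien-1-one) | CCOC1=CC(=O)CC(CCCCCCC/C=C\CCCCCCCC2=CC(OCC)=CC(=O)C2)=C1 | intermediate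
12 | 5,5'-[(Z)-hexadec-8-ene-1,16-diyl]bis(3-ethoxyphenol) | CCOc1cc(O)cc(CCCCCCC/C=C\CCCCCCCc2cc(O)cc(OCC)c2)c1 | intermediate
13 | 5,5'-[(Z)-hexadec-8-ene-1,16-diyl]bis[1,3-bis(dibromoboranyloxy)benzene] | BrB(Br)Oc1cc(OB(Br)Br)cc(CCCCCCC/C=C\CCCCCCCc2cc(OB(Br)Br)cc(OB(Br)Br)c2)c1 | intermediate
14 | 5,5'-[(Z)-hexadec-8-ene-1,16-diyl]bis(benzene-1,3-diol) | Oc1cc(O)cc(CCCCCCC/C=C\CCCCCCCc2cc(O)cc(O)c2)c1 | intermediate
15 | oncostemonol B (3-[(8Z)-16-(3,5-dihydroxyphenyl)hexadec-8-en-1-yl]-5-hydroxyphenyl acetate) | CC(=O)Oc1cc(O)cc(CCCCCCC/C=C\CCCCCCCc2cc(O)cc(O)c2)c1 | target

## Step count and least certain steps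

Total step count: 5. Longest linear sequence: 5 steps (linear from 1; 3 and 7 enter as purchased building blocks).

Step 3 (key step). The most likely failure is interception of a vinylketene by the phenolic hydroxyl of an arene already formed, at the other chain end or in another molecule. Ketene self-condensation is a second possibility. Because two cascades must succeed on every molecule, any loss per terminus counts twice, and incomplete conversion would leave material with one four-membered ring intact. The fallback gives up ring construction and attaches purchased arenes. It sets out from 4, generated from 2 as in step 2. A Kumada coupling of 4 with 1-bromo-3,5-dimethoxybenzene F1 (2.2 equiv, NiCl2(Ph2P(CH2)3PPh2) 3 mol %, THF, rt to reflux) should give (Z)-1,16-bis(3,5-dimethoxyphenyl)hexadec-8-ene F2. All four methyl ethers of F2, which carries no acidic proton, would then be cleaved with B-iodo-9-borabicyclo[3.3.1]nonane (C8H14BI) in hexane at rt, with an ethanolamine work-up. The fallback returns to the route at 14.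

Step 4. What may go wrong is addition of hydrogen bromide across C8'=C9', or its Z-to-E isomerisation by reversible bromine-radical addition, if proton scavenging is incomplete. Cleavage of the ethyl ethers, which are slower than methyl ethers, may also be incomplete at temperatures low enough to spare the alkene. The fallback removes the acidic protons before the Lewis acid is added, and sets out from 12. Silylation (t-BuMe2SiCl, imidazole, DMF) should give 5,5'-[(Z)-hexadec-8-ene-1,16-diyl]bis[1-(tert-butyldimethylsilyloxy)-3-ethoxybenzene] F3. Treatment of F3 with B-iodo-9-borabicyclo[3.3.1]nonane in hexane/CH2Cl2, where no protic acid can form, followed by an ethanolamine work-up, should give 5,5'-[(Z)-hexadec-8-ene-1,16-diyl]bis[3-(tert-butyldimethylsilyloxy)phenol] F4. Any silyl group lost at this stage only anticipates the next operation. n-Bu4NF in THF at 0 °C then returns the route to 14.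

Step 1. The risks are erosion of Z selectivity by secondary metathesis as conversion rises, and double-bond migration by ruthenium hydrides formed on catalyst decomposition. Migration would give chain-length homologues that cannot be removed later. The fallback is a stoichiometric olefination that replaces 1 as the starting material: it sets out from purchasable 8-bromooctan-1-ol F5 and comes back to the route at 2. Heating F5 with PPh3 in MeCN should give (8-hydroxyoctyl)triphenylphosphonium bromide F6, and oxidation of a second portion of F5 (TEMPO cat., PhI(OAc)2, CH2Cl2) should give 8-bromooctanal F7. A salt-free Wittig reaction of F6 (NaN(SiMe3)2, 2.0 equiv, THF, −78 °C, then F7) should give (Z)-16-bromohexadec-8-en-1-ol F8. An Appel bromination (CBr4, PPh3, CH2Cl2, 0 °C) of F8 then returns the route to 2.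

Step 2. Wurtz-type coupling may occur during the twofold magnesium insertion. Proton transfer from C4 of 3 to the basic carbon nucleophile (enolisation instead of addition) would leave reduced chain ends and singly capped material. The fallback changes the metal and the way the carbanion is generated, and sets out from 2. A Finkelstein exchange (NaI, acetone, reflux) should give (Z)-1,16-diiodohexadec-8-ene F9. Iodine–lithium exchange (t-BuLi, 4.2 equiv, Et2O/pentane, −78 °C) should give [(Z)-hexadec-8-ene-1,16-diyl]dilithium F10 without radical coupling. F10 is added at −78 °C to 3 (2.4 equiv), and the route is rejoined at 5, which is hydrolysed to 6 as in step 2.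

Step 5. The four hydroxyls react independently, so acylation spreads over unreacted, mono- and poly-acetylated material. A purely statistical course would cap the monoacetate near two fifths of the material per pass, and the separation load is high. The fallback works by subtraction and sets out from 14. Exhaustive acetylation (Ac2O, Et3N, CH2Cl2) should give 5,5'-[(Z)-hexadec-8-ene-1,16-diyl]bis(benzene-1,3-diyl) tetraacetate F11. Stoichiometrically limited aminolysis with pyrrolidine (3 equiv, CH2Cl2, 0 °C) should remove the first acetate of each ring quickly, because a liberated phenol, largely as its ammonium phenoxide, deactivates the remaining ester on the same ring. The process should therefore pass through 5,5'-[(Z)-hexadec-8-ene-1,16-diyl]bis(3-hydroxyphenyl) diacetate F12 and reduce the problem to removing one of two equivalent acetates. The fallback returns to the route at 15, and other fractions are recycled through F11.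

## Further compounds

F1 | step 3 | 1-bromo-3,5-dimethoxybenzene | COc1cc(Br)cc(OC)c1
F2 | step 3 | (Z)-1,16-bis(3,5-dimethoxyphenyl)hexadec-8-ene | COc1cc(OC)cc(CCCCCCC/C=C\CCCCCCCc2cc(OC)cc(OC)c2)c1
F3 | step 4 | 5,5'-[(Z)-hexadec-8-ene-1,16-diyl]bis[1-(tert-butyldimethylsilyloxy)-3-ethoxybenzene] | CCOc1cc(O[Si](C)(C)C(C)(C)C)cc(CCCCCCC/C=C\CCCCCCCc2cc(O[Si](C)(C)C(C)(C)C)cc(OCC)c2)c1
F4 | step 4 | 5,5'-[(Z)-hexadec-8-ene-1,16-diyl]bis[3-(tert-butyldimethylsilyloxy)phenol] | Oc1cc(O[Si](C)(C)C(C)(C)C)cc(CCCCCCC/C=C\CCCCCCCc2cc(O)cc(O[Si](C)(C)C(C)(C)C)c2)c1
F5 | step 1 | 8-bromooctan-1-ol | OCCCCCCCCBr
F6 | step 1 | (8-hydroxyoctyl)triphenylphosphonium bromide | OCCCCCCCC[P+](c1ccccc1)(c1ccccc1)c1ccccc1.[Br-]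
F7 | step 1 | 8-bromooctanal | O=CCCCCCCCBr
F8 | step 1 | (Z)-16-bromohexadec-8-en-1-ol | OCCCCCCC/C=C\CCCCCCCBr
F9 | step 2 | (Z)-1,16-diiodohexadec-8-ene | ICCCCCCC/C=C\CCCCCCCI
F10 | step 2 | [(Z)-hexadec-8-ene-1,16-diyl]dilithium | [Li]CCCCCCC/C=C\CCCCCCC[Li]
F11 | step 5 | 5,5'-[(Z)-hexadec-8-ene-1,16-diyl]bis(benzene-1,3-diyl) tetraacetate | CC(=O)Oc1cc(OC(C)=O)cc(CCCCCCC/C=C\CCCCCCCc2cc(OC(C)=O)cc(OC(C)=O)c2)c1
F12 | step 5 | 5,5'-[(Z)-hexadec-8-ene-1,16-diyl]bis(3-hydroxyphenyl) diacetate | CC(=O)Oc1cc(O)cc(CCCCCCC/C=C\CCCCCCCc2cc(O)cc(OC(C)=O)c2)c1
A1 | alternative 1 | 1-(7-iodoheptyl)-3,5-bis(methoxymethoxy)benzene | COCOc1cc(CCCCCCCI)cc(OCOC)c1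
A2 | alternative 1 | acetylene | C#C
A3 | alternative 1 | (Z)-1,16-bis[3,5-bis(methoxymethoxy)phenyl]hexadec-8-ene | COCOc1cc(OCOC)cc(CCCCCCC/C=C\CCCCCCCc2cc(OCOC)cc(OCOC)c2)c1
A4 | alternative 2 | (Z)-octadec-9-enedioic acid | OC(=O)CCCCCCC/C=C\CCCCCCCC(=O)O
A5 | alternative 2 | dimethyl (15Z)-3,5,7,24,26,28-hexaoxotriacont-15-enedioate | COC(=O)CC(=O)CC(=O)CC(=O)CCCCCCC/C=C\CCCCCCCC(=O)CC(=O)CC(=O)CC(=O)OC
A6 | alternative 2 | dimethyl 6,6'-[(Z)-hexadec-8-ene-1,16-diyl]bis(2,4-dihydroxybenzoate) | COC(=O)c1c(O)cc(O)cc1CCCCCCC/C=C\CCCCCCCc1cc(O)cc(O)c1C(=O)OC
A7 | alternative 3 | 3,5-dimethoxytoluene | COc1cc(C)cc(OC)c1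
A8 | alternative 3 | (Z)-1,14-dibromotetradec-7-ene | BrCCCCCC/C=C\CCCCCCBr
A9 | alternative 3 | (Z)-1,16-bis(3,5-dimethoxyphenyl)hexadec-8-ene | COc1cc(OC)cc(CCCCCCC/C=C\CCCCCCCc2cc(OC)cc(OC)c2)c1
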